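**Plan**
1. Retrosynthesis: first cut the two C–O bonds of a temporary diphenylmethylene ketal on O6'/O7', then the C3–C3' bond between the two pyranone rings. This leaves two catalogue coumarins, esculetin 1 (used as its ketal 2) and isofraxidin 3, so all four rings are bought and none is built.
2. Enabling feature: each half is a 7-oxygenated coumarin, a ring-locked p-hydroxycinnamate with O7 para to C4a. Oxidation at O7–H of 3 is relayed through C4a and C4 to C3 (α to the lactone C2=O), and because C6 and C8 carry OMe, C3 is the only open carbon terminus.
3. The C3'=C4' bond of the esculetin pyranone is a styrene-type acceptor that takes an electrophilic radical at C3' (C4' radical or cation stabilised by the para O7'). The coupling therefore copies the presumed phenoxyl-radical (8–8'-type) biosynthesis.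
4. Forward order: mask the catechol of 1 (gives 2), join 2 and 3 by anodic dehydrogenative cross-coupling (via 4 to 5), then hydrolyse the ketal (gives 6).
5. Stereochemistry: there is none to set. Compound 6 has no stereocentre, and the C3–C3' axis is flanked only by H4/H4' and the C2/C2' carbonyl oxygens, so it rotates freely.

Key step: step 2

Assumption: the target SMILES carries no stereodescriptor and the molecule is achiral, so it is made as the single achiral compound it is. Esculetin and isofraxidin are both taken as purchasable catalogue compounds.

**Step 1**
Reactants: 1 esculetin (6,7-dihydroxycoumarin)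
Product: 2 esculetin diphenylmethylene ketal (2,2-diphenyl-6H-[1,3]dioxolo[4,5-g]chromen-6-one)
Conditions: Ph2CCl2 (1.5 equiv), Ph2O, 175 °C, N2 stream
Reagents that add atoms: dichlorodiphenylmethane, ClC(Cl)(c1ccccc1)c1ccccc1
Why: Catechol ketalisation with a gem-dichloride, in which the two adjacent phenols replace both chlorides by way of the stabilised chlorodiphenylcarbenium ion and close an unstrained 1,3-benzodioxole; escape of HCl drives it, the lactone is inert in the water-free acidic melt, and the mask has no benzylic C–H to be oxidised later and keeps O7' in conjugation.

**Step 2**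
Reactants: 2 esculetin diphenylmethylene ketal (3 equiv, excess recovered); 3 isofraxidin (7-hydroxy-6,8-dimethoxycoumarin)
Product: 5 arteminorin C 6',7'-diphenylmethylene ketal (7-(7-hydroxy-6,8-dimethoxy-2-oxo-2H-chromen-3-yl)-2,2-diphenyl-6H-[1,3]dioxolo[4,5-g]chromen-6-one), via p-quinone methide tautomer 4 (not isolated)
Conditions: undivided cell, BDD anode | Pt cathode, Bu3NMe O3SOMe (0.1 M), HFIP, 50 °C, constant current 2–3 mA cm−2, 2.0–2.2 F per mol of 3
Reagents that add atoms: none
Why: Proposed new method: at the anode 3, the only partner with a free OH and hence the more easily oxidised one, should lose one electron and the O7 proton to give a phenoxyl radical whose spin is relayed from O7 through C4a to C3, and since C6 and C8 are blocked by OMe this electrophilic α-acyl terminus is the only carbon open to bond formation. It should add to C3' of the styrene-type C3'=C4' bond of 2, the position at which electrophilic radicals are known to attack coumarins because the resulting C4' benzylic radical is stabilised by the para O7'; a second electron transfer and loss of H3' restore the pyranone of the esculetin half and leave p-quinone methide 4, whose doubly activated C3–H moves to O7 so that the isofraxidin half rearomatises to 5, while the cathode turns the two protons into H2. The closest known reaction types are the anodic dehydrogenative phenol–arene cross-coupling at boron-doped diamond in HFIP, the oxidative 8–8' coupling of sinapate esters and the Meerwein-type radical C3–H functionalisation of coumarins; what has not been shown is the vinylogous para carbon of a 7-hydroxycoumarin as the radical terminus and a second coumarin as its acceptor. No ring is closed and no lasting stereocentre is made, C3 of 4 being sp3 only in passing. The step needs cross- over homo-coupling, C–C over C–O coupling and C3' over C5'/C8' attack: the first rests on the gap in oxidation potential between phenol 3 and diether 2, on the excess of 2 and on a low current density that keeps the radical concentration small, the second on the fact that only the C–C adduct drains irreversibly by rearomatisation, and the third on the benzylic stabilisation at C4'. HFIP should prolong the life of the radical and is reduced at Pt at low overpotential, which should spare the reducible enoate units, and 5 has no open carbon terminus left, so that its further oxidation should be unproductive and slow.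

**Step 3**
Reactants: 5 arteminorin C 6',7'-diphenylmethylene ketal
Product: 6 arteminorin C
Conditions: AcOH–H2O (4:1), reflux, Ar
Reagents that add atoms: none
Why: Acid-catalysed ketal hydrolysis, in which protonation opens the dioxole to a doubly benzylic oxocarbenium ion that water carries off as the ketone, while the aryl methyl ethers, the free phenol and both lactones are stable to hot aqueous acetic acid and argon shields the liberated catechol.

**Compound list**
1 | esculetin (6,7-dihydroxycoumarin) | O=c1ccc2cc(O)c(O)cc2o1 | starting material
2 | esculetin diphenylmethylene ketal (2,2-diphenyl-6H-[1,3]dioxolo[4,5-g]chromen-6-one) | O=c1ccc2cc3OC(c4ccccc4)(c4ccccc4)Oc3cc2o1 | intermediate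
3 | isofraxidin (7-hydroxy-6,8-dimethoxycoumarin) | COc1cc2ccc(=O)oc2c(OC)c1O | starting material
4 | p-quinone methide tautomer of 5 (7-oxo, C4=C4a exocyclic, C3 sp3 and racemic, transient) | COC1=CC2=CC(c3cc4cc5OC(c6ccccc6)(c6ccccc6)Oc5cc4oc3=O)C(=O)OC2=C(OC)C1=O | intermediate
5 | arteminorin C 6',7'-diphenylmethylene ketal | COc1cc2cc(-c3cc4cc5OC(c6ccccc6)(c6ccccc6)Oc5cc4oc3=O)c(=O)oc2c(OC)c1O | intermediate
6 | arteminorin C (3-(6,7-dihydroxy-2-oxo-2H-chromen-3-yl)-7-hydroxy-6,8-dimethoxy-2H-chromen-2-one) | COc1cc2cc(-c3cc4cc(O)c(O)cc4oc3=O)c(=O)oc2c(OC)c1O | target

**Step count**
Total steps: 3. Longest linear sequence: 3 (1 → 2 → 5 → 6).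

**Steps most likely to fail**

Step 2. The phenoxyl radical of 3 may pair with itself or couple through oxygen faster than it adds to the weakly nucleophilic C3'=C4' bond of 2. The fallback gives up the C–H/C–H coupling for a Suzuki–Miyaura coupling of pre-functionalised halves, all of it known chemistry, and it sets out from 2 and 3.
- Electrophilic C3 bromination of 2 (NBS, MeCN, rt) gives 7-bromo-2,2-diphenyl-6H-[1,3]dioxolo[4,5-g]chromen-6-one F1.
- Miyaura borylation of F1 (B2pin2, PdCl2(dppf), KOAc, dioxane, 80 °C) gives the coumarin-3-yl pinacol boronate F2.
- Bromination of 3 (NBS, MeCN, 0 °C), directed to C3 because C6 and C8 are blocked, gives 3-bromoisofraxidin F3.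
- F2 and F3 are joined with Pd(OAc)2/SPhos, K3PO4, dioxane–H2O, 80 °C and an acidic work-up. This returns to the route at 5.

Step 1. At 175 °C under evolving HCl the ketalisation may stall after the first substitution, or the catechol may char. The fallback changes the class of mask and the way it is removed, and it sets out from 1.
- Double Williamson benzylation (BnBr, K2CO3, DMF, 60 °C) gives 6,7-bis(benzyloxy)coumarin F4.
- F4 takes the place of 2 in the electrolysis of step 2 with 3. It passes through the corresponding p-quinone methide tautomer F5 to arteminorin C 6',7'-dibenzyl ether F6.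
- Hydrogenolysis of F6 (H2, 1 atm, Pd/C, THF–MeOH, rt, stopped after uptake) returns to the route at 6.

Step 3. Hydrolysis of the hindered diaryl ketal may be slow, and long heating in acid with traces of air may oxidise the liberated catechol. The fallback replaces hydrolysis by reduction and sets out from 5. Hydrogenolysis of the two benzhydrylic C–O bonds (H2, 1 atm, Pd(OH)2/C, THF–MeOH, rt) leads directly to 6 without a new compound.

**Further compounds**
F1 | step 2 | 7-bromo-2,2-diphenyl-6H-[1,3]dioxolo[4,5-g]chromen-6-one | O=c1oc2cc3OC(c4ccccc4)(c4ccccc4)Oc3cc2cc1Br
F2 | step 2 | 2,2-diphenyl-7-(4,4,5,5-tetramethyl-1,3,2-dioxaborolan-2-yl)-6H-[1,3]dioxolo[4,5-g]chromen-6-one | CC1(C)OB(OC1(C)C)c1cc2cc3OC(c4ccccc4)(c4ccccc4)Oc3cc2oc1=O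
F3 | step 2 | 3-bromoisofraxidin (3-bromo-7-hydroxy-6,8-dimethoxycoumarin) | COc1cc2cc(Br)c(=O)oc2c(OC)c1O
F4 | step 1 | 6,7-bis(benzyloxy)coumarin | O=c1ccc2cc(OCc3ccccc3)c(OCc3ccccc3)cc2o1
F5 | step 1 | p-quinone methide tautomer of F6 (C3 sp3, racemic, transient) | COC1=CC2=CC(c3cc4cc(OCc5ccccc5)c(OCc5ccccc5)cc4oc3=O)C(=O)OC2=C(OC)C1=O
F6 | step 1 | arteminorin C 6',7'-dibenzyl ether | COc1cc2cc(-c3cc4cc(OCc5ccccc5)c(OCc5ccccc5)cc4oc3=O)c(=O)oc2c(OC)c1O
F0 | step 3 | none | none
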